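Which species holds most of the G after 4.0 min in Wednesday's flask and in Sunday's, and how much of it?

| flask | G | E | remark | time |
|---|---|---|---|---|
| epsilon | 2 mM | 1.2 mM | run made earlier |  |
| alpha | 2 mM | 3.5 mM | run made earlier |  |
| Wednesday's | 2.0 mM | 1.00 mM |  | 4.0 min |
| Sunday's | 2.0 mM | 3.00 mM |  | 4.0 min |

| run | time / min | Q / % | J / % | L / % | G / % |
|---|---|---|---|---|---|
| epsilon | 1.00 | 64 | 14 | 3 | 18 |
| epsilon | 2.00 | 72 | 8 | 7 | 9 |
| epsilon | 3.00 | 76 | 4 | 7 | 9 |
| epsilon | 4.00 | 85 | 0 | 8 | 6 |
| alpha | 0.333 | 11 | 48 | 38 | 1 |
| alpha | 0.667 | 12 | 52 | 40 | 0 |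
| alpha | 1.50 | 17 | 49 | 33 | 0 |
| alpha | 4.00 | 15 | 48 | 36 | 0 |

(standard deviation of a reading: 2 percentage points)

1. which of these there is most of at the end, counted by the G in it, Wednesday's (J / Q / L / G)
2. which of these there is most of at the end, counted by the G in it, Sunday's (J / Q / L / G)
3. amount of the one of these that there is most of at the end, in percent of the G charged, Wednesday's
4. amount of the one of these that there is most of at the end, in percent of the G charged, Sunday's

- a species is counted by the G in it: one Q counts as two

Wednesday's flask looks like epsilon with slightly less E, and Sunday's looks like alpha with slightly less E. Those two runs end apart. In epsilon J falls to 0 % while Q climbs to 85 %, but in alpha G reads 0 % at 0.667 min and J then stays near 48 %, so J is read as passing into Q by meeting G. Epsilon's E balances if each Q costs one E and each L two, which sums to 1.17 mM against 1.2 mM charged.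

The concentration to follow is then cE. If J forms first order in cE and L second order, L per J goes with cE. Taking mean cE as half the charge, epsilon's readings at 4.00 min give 0.314 mM⁻¹ for the split number, a selectivity factor: L formed per G passed through J (J plus half of Q as counted), per unit of mean cE. Alpha's readings at 4.00 min, with 0.950 mM of E reckoned left and mean cE taken halfway between charge and remainder, give 0.292 mM⁻¹.

In Wednesday's flask E is the limiting reagent. Taken as spent to the end, with J counted as passed into Q, it gives 0.157 L per G passed through J, and the E balance then gives Q at 76.1 %. Sunday's flask should keep J on top, near alpha's reading.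

The forecast says Q at 72 % for Wednesday's, lower than this reckoning, and J at 55 % for Sunday's, on the ground that “E is excess-like, so the result resembles alpha but with less L”.

Wednesday's flask gives Q at 76.3 %, and Sunday's gives J at 49.6 %, 5.4 percentage points under the forecast. Sunday's flask keeps 18.9 % of its E with G at 0 %, while Wednesday's has E at 0 % with G at 17.6 %.

    G + E → J (k = 130 M⁻¹ s⁻¹)
    G + 2 E → L (k = 42000 M⁻² s⁻¹)
    G + J → Q (k = 41.0 M⁻¹ s⁻¹)

On Sunday's mean cE the split number gives 0.560 L per G passed through J, and the flask holds 0.527.

In a flask like Wednesday's but with 4.0 mM of E, which keeps 31.1 % of that charge, the split number gives 0.823 L per G passed through J. The computed flask holds 0.797, with L at 42.3 % and J at 48.6 %.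

(The numbers in the tables are simulated for an exercise, noise included.)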